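Follow r, the substrate reacted over the substrate left, and not the yield.

- oak: left-handed substrate 0.083 M; right-handed substrate 0.083 M; reagent 0.166 M (fed, over 8.0 h); free catalyst 2.3 mM; racemization catalyst 0.17 mM; the very flask that is asked about, followed so far; the fed solution adds 0.20 times the starting volume
- flask: left-handed substrate 0.083 M; reagent 0.166 M (fed, over 8.0 h); free catalyst 2.3 mM; racemization catalyst 0.17 mM; right-handed substrate 0.083 M; time 4.0 d; the fed solution adds 0.20 times the starting volume

oak run (percent of the left-handed substrate and right-handed substrate together charged)

| time / h | left-handed product / % | right-handed product / % |
|---|---|---|
| 8.00 | 1.9 | 1.3 |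
| 15.0 | 6.0 | 3.0 |
| 25.0 | 8.7 | 3.8 |
| 30.0 | 11.1 | 5.3 |
| 40.0 | 13.9 | 8.2 |

(readings scatter by 0.5 percentage points)

- free catalyst is single-handed; left-handed substrate and right-handed substrate are mirror images of each other, charged as a racemate, each of them at the stated concentration
- amounts are per litre of the starting volume; all of the dose is in the solution fed
- an excess is the difference of the two amounts in percent of their sum
- an excess is below zero if the other one leads

- left-handed product and right-handed product together, in percent of the left-handed substrate and right-handed substrate charged together, at 4.0 d
- excess of left-handed product over right-handed product in the product at 4.0 d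
- whether the exchange between left-handed substrate and right-handed substrate keeps pace with the reaction: how far the product's excess at 4.0 d gets from its value without exchange to its value with instant exchange (above 80% keeps pace, below 20% hardly takes part, else lags behind)

In this flask the reagent charge, 0.166 M, equalled the two substrates together, 0.166 M. I took one reagent per product, so both fell by the same share, the rate went as the square of what was left, and r grew in step with time. I replaced the feed by its mean, as if all reagent had arrived at 4.00 h. The oak run's last reading, 22.1% of product at 40.0 h, then gave 0.00788 h⁻¹, which I called K, the slope of r against time from that mid-point, a pseudo-second-order constant with the free catalyst folded in.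

In the first hours the feed brought 0.125 h⁻¹ of the reagent charge, far above K, so reagent piled up. K gave 3.06% at 8.00 h, and the oak run read 3.20% there. In the middle of the oak run the product's excess read 39.2% at 25.0 h and 25.8% at 40.0 h. From the scatter of the readings, these two excesses carried about 5.7 percentage points and 3.2 points, so the drop of 13 points between them was a difference of two scattered readings, and I took no answer on the exchange from it. I kept 25.8% as my excess, as a reading with the narrower scatter. For the end, r reached 0.725 at 4.0 d, which gave 42.0%. I held this to be on the high side, since the left-handed product led and the faster substrate was thinning.

The forecast said 47%, 24% and hardly takes part: “The observed fall matches no exchange, or even lies below it, so racemization hardly takes part.” The flask gave 40.7%, 27.0% and hardly takes part, 1.9% of the way.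

    reagent + free catalyst + left-handed substrate → free catalyst + left-handed product (k = 39.0 M⁻² h⁻¹)
    reagent + free catalyst + right-handed substrate → free catalyst + right-handed product (k = 19.0 M⁻² h⁻¹)
    left-handed substrate + racemization catalyst ⇌ right-handed substrate + racemization catalyst, rate k3*[racemization catalyst]*[left-handed substrate] forward; the back reaction follows from the equilibrium constant (k = 36.0 M⁻¹ h⁻¹)
    2 racemization catalyst → spent catalyst (k = 1500 M⁻¹ h⁻¹)

The flask's yield lay 1.3 points below my reckoning. Its racemization catalyst was down to 21.2% by 0.333 d, when the products stood at 2.23% and 1.10%. The substrates then parted to 24.3% and 35.0% at 4.00 d, while a net 0.149% passed from right-handed to left-handed substrate. In the neighbour flask with 0.0092 M of free catalyst, which stood at 100%, the rate law multiplies K by 4.00, to 0.0315 h⁻¹, so r gives 74.3%. That flask gave 72.0%.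

Readings and results are simulated for substances that don't exist.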